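**Retrosynthetic overview**

1. Target ⇒ terpenoid hydroxy aldehyde + 2,4-diformylphloroglucinol + isobutyl iodide. The C-9′–aryl and C-9′–CH2 bonds are made in one visible-light radical three-component coupling through an ortho-quinone methide, with C-9′ controlled by C-1/C-10.
2. Hydroxy aldehyde ⇒ ester reduction; both tertiary alcohols (axial 4-OH, 11-OH) ⇒ double oxymercuration–demercuration of an octalin diene ester.
3. Octalin ester ⇒ intramolecular Diels–Alder reaction of an acyclic (2E,8E)-trienoate, which sets C-1, C-5 and C-10 from C-7.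
4. Trienoate ⇒ three olefinations of (3S)-6-oxo-3-isopropenylheptanal ⇒ periodate cleavage of (4S)-limonene oxide, the only bought stereocentre (C-7).
5. Ring order: carbocyclic rings A and B close together in the Diels–Alder step; the aromatic ring is bought.

Assumption: (4S)-limonene 1,2-oxide (cis/trans mixture, from (S)-(−)-limonene) and 2,4-diformylphloroglucinol are taken as purchasable; atom labels C-1 to C-15 follow eudesmane numbering of the target and C-9′ is the benzylic carbon.

**Route**

Step 1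
Reactants: 1 (4S)-limonene 1,2-oxide
Product: 3 (3S)-6-oxo-3-(prop-1-en-2-yl)heptanal, via limonene-1,2-diol 2 (not isolated)
Conditions: H5IO6 (1.1 equiv), THF/H2O, 0 °C to rt
Reagents that add atoms: water, O
Why: Periodic acid hydrolyses the epoxide to the diol and cleaves it (Malaprade glycol cleavage) without touching the isopropenyl group or the stereocentre that becomes C-7.

Step 2
Reactants: 3 (3S)-6-oxo-3-(prop-1-en-2-yl)heptanal
Product: 4 (2E,5S)-2-methyl-8-oxo-5-(prop-1-en-2-yl)non-2-enal
Conditions: Ph3P=C(Me)CHO (1.05 equiv), toluene, 80 °C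
Reagents that add atoms: 2-(triphenylphosphoranylidene)propanal, CC(C=O)=P(c1ccccc1)(c1ccccc1)c1ccccc1
Why: Wittig olefination with a stabilised formyl ylide is aldehyde-selective (the methyl ketone is untouched) and gives the (E)-trisubstituted enal.

Step 3
Reactants: 4 (2E,5S)-2-methyl-8-oxo-5-(prop-1-en-2-yl)non-2-enal
Product: 5 (5S,7E)-8-methyl-5-(prop-1-en-2-yl)deca-7,9-dien-2-one
Conditions: Ph3PCH3Br (1.05 equiv), KOtBu, THF, −78 to 0 °C
Reagents that add atoms: methyltriphenylphosphonium bromide, C[P+](c1ccccc1)(c1ccccc1)c1ccccc1.[Br-]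
Why: Wittig methylenation at low temperature is much faster at the enal CHO than at the methyl ketone and gives the (E)-2-methyl-1,3-diene with the alkene geometry retained.

Step 4
Reactants: 5 (5S,7E)-8-methyl-5-(prop-1-en-2-yl)deca-7,9-dien-2-one
Product: 6 ethyl (2E,6S,8E)-3,9-dimethyl-6-(prop-1-en-2-yl)undeca-2,8,10-trienoate
Conditions: (EtO)2P(O)CH2CO2Et, NaH, THF, 0 to 65 °C; (2E) isomer separated on SiO2
Reagents that add atoms: triethyl phosphonoacetate, CCOC(=O)CP(=O)(OCC)OCC
Why: Horner–Wadsworth–Emmons olefination of the methyl ketone gives mainly the (E)-enoate (about 5:1 expected), which has CO2Et cis to the methyl group as required for the cis C-1/C-10 relationship.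

Step 5
Reactants: 6 ethyl (2E,6S,8E)-3,9-dimethyl-6-(prop-1-en-2-yl)undeca-2,8,10-trienoate
Product: 7 ethyl (1S,4aR,6S,8aS)-4,8a-dimethyl-6-(prop-1-en-2-yl)-1,2,4a,5,6,7,8,8a-octahydronaphthalene-1-carboxylate
Conditions: toluene (0.01 M), BHT (cat.), 180 °C, sealed tube
Reagents that add atoms: none
Why: Intramolecular Diels–Alder reaction through a chair-like tether with the isopropenyl group equatorial and the ester endo gives the trans-fused octalin, and suprafacial addition to the (E)-enoate puts CO2Et cis to the new angular methyl, so C-1, C-5 and C-10 are set relative to C-7.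

Step 6
Reactants: 7 ethyl (1S,4aR,6S,8aS)-4,8a-dimethyl-6-(prop-1-en-2-yl)-1,2,4a,5,6,7,8,8a-octahydronaphthalene-1-carboxylate
Product: 9 ethyl (1S,4R,4aS,6S,8aS)-4-hydroxy-6-(2-hydroxypropan-2-yl)-4,8a-dimethyldecahydronaphthalene-1-carboxylate, via bis(acetoxymercurio) adduct 8 (not isolated)
Conditions: Hg(OAc)2 (2.4 equiv), THF/H2O, rt; then NaOH aq, NaBH4, 0 °C
Reagents that add atoms: water, O
Why: Markovnikov oxymercuration–demercuration hydrates both alkenes without a free cation next to C-7; at the ring alkene divalent mercury adds to the face away from the angular methyl and water opens the mercurinium ion trans-diaxially at the tertiary carbon, so the 4-OH is axial and cis to the angular methyl.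

Step 7
Reactants: 9 ethyl (1S,4R,4aS,6S,8aS)-4-hydroxy-6-(2-hydroxypropan-2-yl)-4,8a-dimethyldecahydronaphthalene-1-carboxylate
Product: 10 (1S,4R,4aS,6S,8aS)-4-hydroxy-6-(2-hydroxypropan-2-yl)-4,8a-dimethyldecahydronaphthalene-1-carbaldehyde (in equilibrium with its bridged lactol tautomer)
Conditions: iBu2AlH (3.5 equiv), CH2Cl2, −78 °C; KNaC4H4O6 aq
Reagents that add atoms: none
Why: Low-temperature iBu2AlH reduction of the hindered ester stops at the aldehyde oxidation level, and C-1 keeps its equatorial, thermodynamically preferred configuration.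

Step 8
Reactants: 10 (1S,4R,4aS,6S,8aS)-4-hydroxy-6-(2-hydroxypropan-2-yl)-4,8a-dimethyldecahydronaphthalene-1-carbaldehyde; 11 2,4,6-trihydroxybenzene-1,3-dicarbaldehyde (2,4-diformylphloroglucinol)
Product: 13 5-[(1R)-1-[(1R,4R,4aS,6S,8aR)-4-hydroxy-6-(2-hydroxypropan-2-yl)-4,8a-dimethyldecahydronaphthalen-1-yl]-3-methylbutyl]-2,4,6-trihydroxybenzene-1,3-dicarbaldehyde, via ortho-quinone methide 12 (not isolated)
Conditions: NaOAc (2 equiv), AcOH/ClCH2CH2Cl 1:3, 60 °C, 4 h; then 25 °C, iBuI (5 equiv), (Me3Si)3SiH (2.5 equiv, added over 6 h), blue LEDs (450 nm)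
Reagents that add atoms: 1-iodo-2-methylpropane (isobutyl iodide), CC(C)CI
Why: Proposed new method: a visible-light three-component "carbonyl alkylative ortho-hydroxyarylation" in which acetate-buffered Knoevenagel-type condensation of aldehyde 10 with the free ring position of 11 gives ortho-quinone methide 12, the light-started (Me3Si)3Si radical abstracts iodine from isobutyl iodide, the nucleophilic isobutyl radical adds to the exocyclic carbon of electron-poor 12 with rearomatisation, and the phenoxyl radical takes H from (Me3Si)3SiH to carry the chain; A(1,3) strain holds H-1 in the plane of the quinone methide so the radical enters on the C-2 methylene side, anti to the quaternary C-10, which gives the (9′R) centre; the closest known reaction types are the visible-light silane-mediated carbonyl alkylative amination (alkyl radical addition to iminium ions formed in situ) and alkyl-radical 1,6-additions to para-quinone methides, neither shown for an acylphloroglucinol ortho-quinone methide formed in situ from an aliphatic aldehyde.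

**Compound list**

1 | (4S)-1-methyl-4-(prop-1-en-2-yl)-7-oxabicyclo[4.1.0]heptane ((4S)-limonene 1,2-oxide, cis/trans mixture at the epoxide) | CC12OC1C[C@@H](C(C)=C)CC2 | starting material
2 | (4S)-1-methyl-4-(prop-1-en-2-yl)cyclohexane-1,2-diol (limonene-1,2-diol, mixture at C-1/C-2) | CC1(O)C(O)C[C@@H](C(C)=C)CC1 | intermediate (not isolated)
3 | (3S)-6-oxo-3-(prop-1-en-2-yl)heptanal | O=CC[C@@H](C(C)=C)CCC(C)=O | intermediate
4 | (2E,5S)-2-methyl-8-oxo-5-(prop-1-en-2-yl)non-2-enal | O=C/C(C)=C/C[C@@H](C(C)=C)CCC(C)=O | intermediate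
5 | (5S,7E)-8-methyl-5-(prop-1-en-2-yl)deca-7,9-dien-2-one | C=C/C(C)=C/C[C@@H](C(C)=C)CCC(C)=O | intermediate
6 | ethyl (2E,6S,8E)-3,9-dimethyl-6-(prop-1-en-2-yl)undeca-2,8,10-trienoate | C=C/C(C)=C/C[C@@H](C(C)=C)CC/C(C)=C/C(=O)OCC | intermediate
7 | ethyl (1S,4aR,6S,8aS)-4,8a-dimethyl-6-(prop-1-en-2-yl)-1,2,4a,5,6,7,8,8a-octahydronaphthalene-1-carboxylate (trans-fused; CO2Et cis to the angular methyl) | CCOC(=O)[C@H]1CC=C(C)[C@H]2C[C@@H](C(C)=C)CC[C@]12C | intermediate
8 | ethyl (1S,3S,4S,4aS,6S,8aS)-3-(acetoxymercurio)-6-[1-(acetoxymercurio)-2-hydroxypropan-2-yl]-4-hydroxy-4,8a-dimethyldecahydronaphthalene-1-carboxylate (ring HgOAc trans-diaxial to the 4-OH; mixture at the side-chain carbinol carbon) | CCOC(=O)[C@H]1C[C@H]([Hg]OC(C)=O)[C@@](C)(O)[C@H]2C[C@@H](C(C)(O)C[Hg]OC(C)=O)CC[C@]12C | intermediate (not isolated)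
9 | ethyl (1S,4R,4aS,6S,8aS)-4-hydroxy-6-(2-hydroxypropan-2-yl)-4,8a-dimethyldecahydronaphthalene-1-carboxylate | CCOC(=O)[C@H]1CC[C@@](C)(O)[C@H]2C[C@@H](C(C)(C)O)CC[C@]12C | intermediate
10 | (1S,4R,4aS,6S,8aS)-4-hydroxy-6-(2-hydroxypropan-2-yl)-4,8a-dimethyldecahydronaphthalene-1-carbaldehyde | O=C[C@H]1CC[C@@](C)(O)[C@H]2C[C@@H](C(C)(C)O)CC[C@]12C | intermediate
11 | 2,4,6-trihydroxybenzene-1,3-dicarbaldehyde (2,4-diformylphloroglucinol) | O=Cc1c(O)cc(O)c(C=O)c1O | starting material
12 | ortho-quinone methide: 3,5-diformyl-2,4-dihydroxy-6-(terpenylmethylidene)cyclohexa-2,4-dien-1-one, where terpenyl is the (1R,4R,4aS,6S,8aR)-4-hydroxy-6-(2-hydroxypropan-2-yl)-4,8a-dimethyldecahydronaphthalen-1-yl group (exocyclic alkene geometry not fixed) | O=C1C(C=O)=C(O)C(C=O)=C(O)C1=C[C@H]1CC[C@@](C)(O)[C@H]2C[C@@H](C(C)(C)O)CC[C@]12C | intermediate (not isolated)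
13 | 5-[(1R)-1-[(1R,4R,4aS,6S,8aR)-4-hydroxy-6-(2-hydroxypropan-2-yl)-4,8a-dimethyldecahydronaphthalen-1-yl]-3-methylbutyl]-2,4,6-trihydroxybenzene-1,3-dicarbaldehyde | CC(C)C[C@@H](c1c(O)c(C=O)c(O)c(C=O)c1O)[C@H]1CC[C@@](C)(O)[C@H]2C[C@@H](C(C)(C)O)CC[C@]12C | target

**Step count and risks**

Total step count: 8. Longest linear sequence: 8 (1 to 13; 11 is bought).

The three steps most likely to fail:

Step 8 (proposed new step). The hindered, neopentyl-type aldehyde may condense slowly, the isobutyl radical may be reduced by the silane before it meets 12 (hence slow silane addition and excess iodide), 12 may be reduced directly, and the diastereoselectivity at C-9′ is predicted, not demonstrated. The fallback uses known chemistry, sets out from 10 and 11 and returns at 13. Heating 10 and 11 with NaOAc in AcOH in the presence of 2-methylallyltrimethylsilane lets the thermally formed 12 be captured by Hosomi–Sakurai-type allylation, under the same A(1,3) facial bias, to give the 2-methylallyl phenol F1. Hydrogenation of its 1,1-disubstituted alkene (H2, RhCl(PPh3)3, benzene/EtOH, rt) then gives 13.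

Step 5. The β,β-disubstituted enoate is a sluggish dienophile, and purely thermal cyclisation may give a trans/cis-fused mixture. The fallback sets out from 6 and returns at 10. Reduction with iBu2AlH gives the trienol F2, and MnO2 oxidation gives the trienal F3. Me2AlCl-promoted intramolecular Diels–Alder reaction at −78 °C gives the octalin aldehyde F4, endo-selectively and with C-1 able to epimerise to the equatorial aldehyde. Hg(OAc)2/H2O followed by NaBH4 hydrates both alkenes and reduces the aldehyde to the triol F5. TEMPO/PhI(OAc)2 then oxidises only the primary alcohol to give 10.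

Step 6. Water must attack C-4 syn-axial to the angular methyl, the trisubstituted alkene may react incompletely, and the ester may be partly saponified. The fallback sets out from 7 and returns at 10. Mukaiyama hydration (Co(acac)2, PhSiH3, O2) of the isopropenyl group alone gives the hydroxy ester F6, and LiOH gives the acid F7. Iodolactonisation (I2, NaHCO3) gives the bridged iodolactone F8, in which the oxygen at C-4 is forced onto the face of the C-1 carboxyl. Bu3SnH/AIBN gives the lactone F9, and iBu2AlH reduction gives 10, obtained as its ring-closed lactol tautomer.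

**Further compounds**

F1 | step 8 | 5-[(1R)-1-[(1R,4R,4aS,6S,8aR)-4-hydroxy-6-(2-hydroxypropan-2-yl)-4,8a-dimethyldecahydronaphthalen-1-yl]-3-methylbut-3-enyl]-2,4,6-trihydroxybenzene-1,3-dicarbaldehyde | C=C(C)C[C@@H](c1c(O)c(C=O)c(O)c(C=O)c1O)[C@H]1CC[C@@](C)(O)[C@H]2C[C@@H](C(C)(C)O)CC[C@]12C
F2 | step 5 | (2E,6S,8E)-3,9-dimethyl-6-(prop-1-en-2-yl)undeca-2,8,10-trien-1-ol | C=C/C(C)=C/C[C@@H](C(C)=C)CC/C(C)=C/CO
F3 | step 5 | (2E,6S,8E)-3,9-dimethyl-6-(prop-1-en-2-yl)undeca-2,8,10-trienal | C=C/C(C)=C/C[C@@H](C(C)=C)CC/C(C)=C/C=O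
F4 | step 5 | (1S,4aR,6S,8aS)-4,8a-dimethyl-6-(prop-1-en-2-yl)-1,2,4a,5,6,7,8,8a-octahydronaphthalene-1-carbaldehyde | O=C[C@H]1CC=C(C)[C@H]2C[C@@H](C(C)=C)CC[C@]12C
F5 | step 5 | triol corresponding to 10 with CH2OH in place of CHO at C-1 | OC[C@H]1CC[C@@](C)(O)[C@H]2C[C@@H](C(C)(C)O)CC[C@]12C
F6 | step 6 | ethyl (1S,4aR,6S,8aS)-6-(2-hydroxypropan-2-yl)-4,8a-dimethyl-1,2,4a,5,6,7,8,8a-octahydronaphthalene-1-carboxylate | CCOC(=O)[C@H]1CC=C(C)[C@H]2C[C@@H](C(C)(C)O)CC[C@]12C
F7 | step 6 | (1S,4aR,6S,8aS)-6-(2-hydroxypropan-2-yl)-4,8a-dimethyl-1,2,4a,5,6,7,8,8a-octahydronaphthalene-1-carboxylic acid | OC(=O)[C@H]1CC=C(C)[C@H]2C[C@@H](C(C)(C)O)CC[C@]12C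
F8 | step 6 | bridged iodolactone: C-1 carboxyl lactonised onto the C-4 oxygen, iodine at C-3 trans to the lactone oxygen | O=C3[C@H]1C[C@H](I)[C@@](C)(O3)[C@H]2C[C@@H](C(C)(C)O)CC[C@]12C
F9 | step 6 | bridged lactone: C-1 carboxyl lactonised onto the C-4 oxygen (2-oxabicyclo[2.2.2]octan-3-one fused to ring B) | O=C3[C@H]1CC[C@@](C)(O3)[C@H]2C[C@@H](C(C)(C)O)CC[C@]12C
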